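**Retrosynthetic overview**

1. Numbering used: C1 = lactone carbonyl, C2, C3 = CH–O–O, C4 = quaternary C(CH3)–O(lactone), C5 = ring CH2, C6 = quaternary C(CH3)(side chain)–O–O; ring A = 1,2-dioxane, ring B = γ-lactone. Late disconnections: ArOH ⇐ ArO–TIPS; the two CH2 groups next to C6 ⇐ C≡C (diimide); C1=O ⇐ methyl acetal (oxidation).
2. Key disconnection: ring A is cut at C5–C6 and at O–C3, and ring B at C4–O. A propargylic α-methoxy hydroperoxide (C6 with its O–O) and (2E)-4-methylpenta-2,4-dienal (C1–C5) are joined in one flask: amine-catalysed peroxide conjugate addition (O–C3, sets C3), then a peroxycarbenium Prins-type cyclisation (C5–C6, sets C6 and C4). Ring A closes first, ring B directly after.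
3. Enabling feature: in ring A, C6 bears O–O and no hydrogen, so it can be a peroxycarbenium carbon. C3 is β to the C1 carbonyl, so it can accept the peroxide by conjugate addition. C4 is tertiary, oxygenated and 1,3 to C6, which is exactly where the cation arises when the CH2 terminus (C5) of a C4=C5 isopropenyl group attacks C6; its oxygen then comes from C1 and closes ring B cis-fused.
4. The side chain is carried as an alkyne on C6: slim alkynyl versus methyl is what differentiates the two faces of the peroxycarbenium ion in the chair transition state.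
5. Fragments: the hydroperoxide from 4-bromophenol, 1,8-dibromooctane and 2-methylbut-1-en-3-yne (Grignard coupling, acetylide alkylation, ozonolysis in methanol); the dienal from 2-methylprop-2-enal by Wittig reaction.

Key step: step 6

Remark on the chemistry: the sense of induction in step 6 is taken from the usual shielding model for (E)-iminium ions of 2-(diarylsilyloxymethyl)pyrrolidines (attack anti to the diarylmethyl group); for the (R)-catalyst this opens the Re face of C3.

**Step 1**
Reactants: 1 4-bromophenol
Product: 2 (4-bromophenoxy)triisopropylsilane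
Conditions: TIPSCl, imidazole, DMF, rt
Reagents that add atoms: chlorotriisopropylsilane, CC(C)[Si](Cl)(C(C)C)C(C)C
Why: Silyl ether protection of the phenol masks the acidic OH for the organometallic steps; no stereocentre is formed.

**Step 2**
Reactants: 2 (4-bromophenoxy)triisopropylsilane; 3 1,8-dibromooctane
Product: 5 [4-(8-bromooctyl)phenoxy]triisopropylsilane, via aryl Grignard reagent 4 (not isolated)
Conditions: Mg, THF, reflux; then added to 3 (3 equiv), Li2CuCl4 (3 mol%), THF, −10 °C to rt
Reagents that add atoms: none
Why: Copper-catalysed cross-coupling of an aryl Grignard reagent with a primary alkyl bromide, the excess of symmetric dibromide limiting double arylation; no stereocentre is formed.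

**Step 3**
Reactants: 6 2-methylbut-1-en-3-yne; 5 [4-(8-bromooctyl)phenoxy]triisopropylsilane
Product: 8 enyne (isopropenyl alkyne carrying the aryloctyl chain), via lithium acetylide 7 (not isolated)
Conditions: n-BuLi, THF, −78 °C; then 5, DMPU, −78 °C to rt
Reagents that add atoms: none
Why: SN2 alkylation of a lithium acetylide by a primary bromide in THF/DMPU; no stereocentre is formed.

**Step 4**
Reactants: 8 enyne
Product: 10 racemic propargylic α-methoxy hydroperoxide, via carbonyl oxide 9 (not isolated)
Conditions: O3 (1 equiv, indicator dye), CH2Cl2/MeOH 4:1, −78 °C; N2 purge, no reductive work-up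
Reagents that add atoms: ozone, [O-][O+]=O; methanol, CO
Why: Criegee ozonolysis in methanol: ozone adds to the 1,1-disubstituted alkene far faster than to the alkyne or the arene, the primary ozonide opens to formaldehyde and the disubstituted carbonyl oxide, and methanol traps the latter; the new stereocentre is racemic, which does not matter because it becomes planar in step 6.

**Step 5**
Reactants: 11 2-methylprop-2-enal; 12 (triphenylphosphoranylidene)acetaldehyde
Product: 13 (2E)-4-methylpenta-2,4-dienal
Conditions: PhMe, 70 °C, sealed vessel, 11 in threefold excess; distillation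
Reagents that add atoms: none
Why: Wittig reaction of a formyl-stabilised ylide gives the (E)-alkene, and the excess of 11 suppresses a second homologation; no stereocentre is formed.

**Step 6**
Reactants: 10 racemic propargylic α-methoxy hydroperoxide; 13 (2E)-4-methylpenta-2,4-dienal
Product: 15 cis-fused bicyclic peroxy acetal (ring A and the methyl acetal of ring B; anomer mixture), via β-peroxy aldehyde 14 (not isolated)
Conditions: (R)-2-{bis[3,5-bis(trifluoromethyl)phenyl][(trimethylsilyl)oxy]methyl}pyrrolidine (10 mol%), CH2Cl2, 0 °C; then 4 Å molecular sieves, TMSOTf (30 mol%), −78 to −40 °C; Et3N quench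
Reagents that add atoms: none
Why: Proposed new method: the amine and 13 give an (E)-iminium ion whose Re face at C3 is open, the hydroperoxide of 10 (a hard alpha-effect nucleophile) adds 1,4 and hydrolysis releases aldehyde 14 with (3R) configuration (closest known type: diarylprolinol silyl ether catalysed peroxidation of enals); TMSOTf then ionises the C6–OCH3 bond to an alkynyl-stabilised peroxycarbenium ion (closest known type: Lewis acid cyclisation of unsaturated monoperoxyketals, a Prins-type reaction). Ring A closes by 6-endo-trig attack of the alkene CH2 (C5) on C6, the only mode that leaves a tertiary cation (C4), and ring B closes by five-membered capture of this cation by the aldehyde oxygen, the resulting oxolanylium ion taking up the methoxy group that was released. C3 is controlled by the catalyst; C6 by a chair transition state in which the C3 side chain is equatorial and the rod-like alkynyl group, which sits syn to the O–O bond in the peroxycarbenium ion, becomes axial while CH3 becomes equatorial, that is, side chain cis to the C3 substituent as in the target; C4 by the two-atom tether, which allows only the cis ring fusion; the acetal carbon is not controlled and ceases to be a stereocentre in step 7. The step needs 1,4- and not 1,6-addition and peroxide and not epoxide formation in the first stage (secured by the hard nucleophile, the hindered tertiary peroxide and the low temperature), and C–O and not O–O heterolysis plus internal and not external capture of the cation in the second (secured by the alkynyl-stabilised cation and the five-membered reach of the aldehyde).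

**Step 7**
Reactants: 15 cis-fused bicyclic peroxy acetal
Product: 16 alkynyl peroxylactone
Conditions: CrO3, H2SO4, H2O, acetone, 0 °C
Reagents that add atoms: water, O
Why: Jones oxidation: aqueous acid opens the methyl acetal to the lactol and hexavalent chromium oxidises it to the γ-lactone, both anomers converging, while the dialkyl peroxide, the alkyne and the aryl silyl ether should survive; no stereocentre is touched.

**Step 8**
Reactants: 16 alkynyl peroxylactone
Product: 18 TIPS-protected plakortolide S, via cis-alkene 17 (not isolated)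
Conditions: KO2CN=NCO2K (large excess, in portions), AcOH, MeOH/CH2Cl2, 0 °C to rt
Reagents that add atoms: none
Why: Diimide reduction: diazene made in the flask delivers H2 to the alkyne and then to the cis-alkene through a concerted cyclic transition state and leaves the O–O bond intact, which catalytic hydrogenation would endanger; no stereocentre is touched (the descriptor at C6 changes only because the priorities change).

**Step 9**
Reactants: 18 TIPS-protected plakortolide S
Product: 19 plakortolide S
Conditions: TBAF, AcOH, THF, 0 °C
Reagents that add atoms: none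
Why: Fluoride cleavage of the aryl silyl ether, buffered with acetic acid so that no base opens ring A by β-elimination across C2–C3 or by Kornblum–DeLaMare fragmentation at C3–H; no stereocentre is touched.

**Compound list**

1 | 4-bromophenol | Oc1ccc(Br)cc1 | starting material
2 | (4-bromophenoxy)triisopropylsilane | CC(C)[Si](Oc1ccc(Br)cc1)(C(C)C)C(C)C | intermediate
3 | 1,8-dibromooctane | BrCCCCCCCCBr | starting material
4 | {4-[(triisopropylsilyl)oxy]phenyl}magnesium bromide | Br[Mg]c1ccc(O[Si](C(C)C)(C(C)C)C(C)C)cc1 | intermediate
5 | [4-(8-bromooctyl)phenoxy]triisopropylsilane | BrCCCCCCCCc1ccc(O[Si](C(C)C)(C(C)C)C(C)C)cc1 | intermediate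
6 | 2-methylbut-1-en-3-yne | C=C(C)C#C | starting material
7 | lithium 3-methylbut-3-en-1-yn-1-ide | [Li]C#CC(C)=C | intermediate
8 | triisopropyl[4-(11-methyldodec-11-en-9-yn-1-yl)phenoxy]silane | C=C(C)C#CCCCCCCCCc1ccc(O[Si](C(C)C)(C(C)C)C(C)C)cc1 | intermediate
9 | carbonyl oxide of 12-{4-[(triisopropylsilyl)oxy]phenyl}dodec-3-yn-2-one | CC(=[O+][O-])C#CCCCCCCCCc1ccc(O[Si](C(C)C)(C(C)C)C(C)C)cc1 | intermediate
10 | rac-[4-(11-hydroperoxy-11-methoxydodec-9-yn-1-yl)phenoxy]triisopropylsilane | CC(OC)(OO)C#CCCCCCCCCc1ccc(O[Si](C(C)C)(C(C)C)C(C)C)cc1 | intermediate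
11 | 2-methylprop-2-enal | C=C(C)C=O | starting material
12 | (triphenylphosphoranylidene)acetaldehyde | O=CC=P(c1ccccc1)(c1ccccc1)c1ccccc1 | starting material
13 | (2E)-4-methylpenta-2,4-dienal | C=C(C)/C=C/C=O | intermediate
14 | (3R)-3-[(2-methoxy-12-{4-[(triisopropylsilyl)oxy]phenyl}dodec-3-yn-2-yl)peroxy]-4-methylpent-4-enal, both configurations at the peroxyketal carbon | O=CC[C@H](C(C)=C)OOC(C)(OC)C#CCCCCCCCCc1ccc(O[Si](C(C)C)(C(C)C)C(C)C)cc1 | intermediate
15 | (1R,4R,6R,8RS)-8-methoxy-4,6-dimethyl-4-(10-{4-[(triisopropylsilyl)oxy]phenyl}dec-1-yn-1-yl)-2,3,7-trioxabicyclo[4.3.0]nonane (cis-fused; alkynyl cis to the ring B oxygen on C4; anomer mixture) | C[C@]1(C#CCCCCCCCCc2ccc(O[Si](C(C)C)(C(C)C)C(C)C)cc2)C[C@@]2(C)OC(OC)C[C@H]2OO1 | intermediate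
16 | (1R,4R,6R)-4,6-dimethyl-4-(10-{4-[(triisopropylsilyl)oxy]phenyl}dec-1-yn-1-yl)-2,3,7-trioxabicyclo[4.3.0]nonan-8-one | C[C@]1(C#CCCCCCCCCc2ccc(O[Si](C(C)C)(C(C)C)C(C)C)cc2)C[C@@]2(C)OC(=O)C[C@H]2OO1 | intermediate
17 | (1R,4R,6R)-4,6-dimethyl-4-[(1Z)-10-{4-[(triisopropylsilyl)oxy]phenyl}dec-1-en-1-yl]-2,3,7-trioxabicyclo[4.3.0]nonan-8-one | C[C@]1(/C=C\CCCCCCCCc2ccc(O[Si](C(C)C)(C(C)C)C(C)C)cc2)C[C@@]2(C)OC(=O)C[C@H]2OO1 | intermediate
18 | (1R,4S,6R)-4,6-dimethyl-4-(10-{4-[(triisopropylsilyl)oxy]phenyl}decyl)-2,3,7-trioxabicyclo[4.3.0]nonan-8-one | C[C@]1(CCCCCCCCCCc2ccc(O[Si](C(C)C)(C(C)C)C(C)C)cc2)C[C@@]2(C)OC(=O)C[C@H]2OO1 | intermediate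
19 | plakortolide S, (1R,4S,6R)-4-[10-(4-hydroxyphenyl)decyl]-4,6-dimethyl-2,3,7-trioxabicyclo[4.3.0]nonan-8-one | C[C@]1(CCCCCCCCCCc2ccc(O)cc2)C[C@@]2(C)OC(=O)C[C@H]2OO1 | target

**Step count and risks**

Total steps: 9. Longest linear sequence: 8 steps (1, 2, 3, 4, 6, 7, 8, 9).

Step 6 (proposed new method). What may go wrong: collapse of the peroxy-enamine to an epoxide, or 1,6-addition, in the amine stage; proton loss from the C4 cation, its capture by the released methoxy group, or O–O heterolysis in the acid stage; insufficient discrimination between axial alkynyl and axial methyl at C6. Fallback (known reactions, run separately): from 10 and 13 only the amine-catalysed peroxidation is run and 14 is isolated. Buffered Pinnick oxidation (NaClO2, NaH2PO4, 2-methylbut-2-ene, t-BuOH/H2O) then gives the (3R)-β-peroxy acid F1. SnCl4 in CH2Cl2 at −78 °C performs the Lewis acid cyclisation known for unsaturated monoperoxyketals, now ended by the carboxylic acid as in a cation–olefin lactonisation, and should deliver lactone 16 directly, where the route is rejoined (step 7 falls away).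

Step 8. What may go wrong: the reduction stalls at the cis-alkene next to the quaternary C6 because diazene disproportionates faster than it is transferred. Fallback (the alkyne is given up as control element and a saturated chain is carried through): Grignard reagent 4 is coupled with 1,10-dibromodecane (Li2CuCl4) to the bromide F2, which with isopropenylmagnesium bromide (Li2CuCl4) gives the terminal alkene F3. Ozonolysis in CH2Cl2/MeOH gives the saturated α-methoxy hydroperoxide F4. Under the conditions of step 6 with 13 this should give, through the saturated β-peroxy aldehyde F5, the saturated acetal F6 together with its C6 epimer F7; without the alkyne little preference at C6 is expected, so the two are separated by chromatography. Oxidation of F6 with CrO3/H2SO4 as in step 7 gives 18, where the route is rejoined.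

Step 4. What may go wrong: opening of the primary ozonide in the other direction (formaldehyde oxide plus ynone), so that the carbonyl oxide is not placed on C6. Fallback (the peroxyketal is made by ketal exchange instead of carbonyl oxide trapping): from 8, ozonolysis with Me2S work-up gives the ynone F8 whichever way the primary ozonide opens. HC(OMe)3, MeOH and catalytic camphorsulfonic acid give the dimethyl ketal F9. Exchange of one methoxy group with ethereal H2O2 and catalytic acid (the known perhydrolysis of ketals) gives 10, where the route is rejoined.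

**Further compounds**

F1 | step 6 | (3R)-3-[(2-methoxy-12-{4-[(triisopropylsilyl)oxy]phenyl}dodec-3-yn-2-yl)peroxy]-4-methylpent-4-enoic acid | OC(=O)C[C@H](C(C)=C)OOC(C)(OC)C#CCCCCCCCCc1ccc(O[Si](C(C)C)(C(C)C)C(C)C)cc1
F2 | step 8 | [4-(10-bromodecyl)phenoxy]triisopropylsilane | BrCCCCCCCCCCc1ccc(O[Si](C(C)C)(C(C)C)C(C)C)cc1
F3 | step 8 | triisopropyl[4-(11-methyldodec-11-en-1-yl)phenoxy]silane | C=C(C)CCCCCCCCCCc1ccc(O[Si](C(C)C)(C(C)C)C(C)C)cc1
F4 | step 8 | rac-[4-(11-hydroperoxy-11-methoxydodecyl)phenoxy]triisopropylsilane | CC(OC)(OO)CCCCCCCCCCc1ccc(O[Si](C(C)C)(C(C)C)C(C)C)cc1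
F5 | step 8 | (3R)-3-[(2-methoxy-12-{4-[(triisopropylsilyl)oxy]phenyl}dodecan-2-yl)peroxy]-4-methylpent-4-enal | O=CC[C@H](C(C)=C)OOC(C)(OC)CCCCCCCCCCc1ccc(O[Si](C(C)C)(C(C)C)C(C)C)cc1
F6 | step 8 | (1R,4S,6R,8RS)-8-methoxy-4,6-dimethyl-4-(10-{4-[(triisopropylsilyl)oxy]phenyl}decyl)-2,3,7-trioxabicyclo[4.3.0]nonane | C[C@]1(CCCCCCCCCCc2ccc(O[Si](C(C)C)(C(C)C)C(C)C)cc2)C[C@@]2(C)OC(OC)C[C@H]2OO1
F7 | step 8 | (1R,4R,6R,8RS)-8-methoxy-4,6-dimethyl-4-(10-{4-[(triisopropylsilyl)oxy]phenyl}decyl)-2,3,7-trioxabicyclo[4.3.0]nonane | C[C@@]1(CCCCCCCCCCc2ccc(O[Si](C(C)C)(C(C)C)C(C)C)cc2)C[C@@]2(C)OC(OC)C[C@H]2OO1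
F8 | step 4 | 12-{4-[(triisopropylsilyl)oxy]phenyl}dodec-3-yn-2-one | CC(=O)C#CCCCCCCCCc1ccc(O[Si](C(C)C)(C(C)C)C(C)C)cc1
F9 | step 4 | [4-(11,11-dimethoxydodec-9-yn-1-yl)phenoxy]triisopropylsilane | CC(OC)(OC)C#CCCCCCCCCc1ccc(O[Si](C(C)C)(C(C)C)C(C)C)cc1
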